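**Plan**

- Retrosynthesis, in order: the C7–O ester bond (late stearoylation of the tertiary ketol); the C6–C7 bond of the carbocycle; C4a–C8a together with C5–C6 (one palladium cascade that closes the pyran and adds the formyl carbon); C1–O2 (oxa-Michael addition of the side-chain alcohol to an ynone).
- Enabling feature: C6(=O)–C7(OH)(CH3) next to C8=O is an acyloin unit, and C5–C6 and C8a–C8 sit cis on the C4a–C8a bond of ring A. An aldehyde at C6 and a methyl ketone at C7 can therefore be joined by an intramolecular crossed aldehyde–ketone benzoin reaction.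
- Forward: a lactate-derived ynone and (R)-pent-4-yn-2-ol give a β-alkoxy enone, then its α-iodide; ring A (dihydropyran: O2, C1, C8a, C4a, C4, C3) is closed with a Z enal; the 1,2-dione is unveiled; ring B (C4a, C5, C6, C7, C8, C8a) is closed by the benzoin reaction; stearoyl chloride caps C7–OH.
- Stereochemistry: C3 comes from (R)-pent-4-yn-2-ol. The Z exocyclic alkene comes from syn-carbopalladation. C7 is set by a chiral triazolium carbene (catalyst control).
- Ring A is closed before ring B so that C8a is fully substituted; the ketol then cannot lose its C7 configuration through a pseudo-symmetric vinylogous acid.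

Key step: step 8

Remark: atoms are numbered as in isochromene (C1, O2, C3, C4, C4a, C5, C6, C7, C8, C8a).
Remark: the sense of induction of the triazolium salt at C7 is assigned by analogy; should it prove opposite, the (5aR,10bS) antipode of the same salt is used, and because C3 is fixed the two C7 epimers are diastereomers that can be separated.
Remark: catalyst-bound species of the catalytic cycles (organopalladium complexes, carbene adducts) are described in words and carry no number.
Remark: the lactate-derived stereocentre is sacrificial (erased in step 7), so its integrity is not critical; compound 1 is taken as a catalogue compound (otherwise one silylation of ethyl (S)-lactate).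

**Step 1**
Reactants: 1 ethyl (S)-2-[(tert-butyldimethylsilyl)oxy]propanoate
Product: 2 (S)-2-[(tert-butyldimethylsilyl)oxy]-N-methoxy-N-methylpropanamide
Conditions: MeNHOMe·HCl, iPrMgCl, THF, −20 → 0 °C
Reagents that add atoms: N,O-dimethylhydroxylamine hydrochloride, CNOC.Cl
Why: Aminolysis of the ester by the chloromagnesium amide made in the flask is the standard ester-to-Weinreb-amide conversion and should leave the silyl ether and the α-stereocentre untouched.

**Step 2**
Reactants: 2 (S)-2-[(tert-butyldimethylsilyl)oxy]-N-methoxy-N-methylpropanamide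
Product: 4 (S)-4-[(tert-butyldimethylsilyl)oxy]pent-1-yn-3-one, via magnesium hemiaminal chelate 3 (not isolated)
Conditions: HC≡CMgBr, THF, 0 °C; then inverse quench into cold 1 M HCl
Reagents that add atoms: ethynylmagnesium bromide, C#C[Mg]Br
Why: Grignard addition to a Weinreb amide (Weinreb ketone synthesis) stops at chelate 3, which collapses to the ynone only on acidic quench, so over-addition is avoided and the protonated amine cannot add to the ynone.

**Step 3**
Reactants: 4 (S)-4-[(tert-butyldimethylsilyl)oxy]pent-1-yn-3-one; 5 (R)-pent-4-yn-2-ol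
Product: 6 (1E,4S)-4-[(tert-butyldimethylsilyl)oxy]-1-[(2R)-pent-4-yn-2-yloxy]pent-1-en-3-one
Conditions: PMe3 (10 mol %), CH2Cl2, 0 °C → rt
Reagents that add atoms: none
Why: Phosphine-catalysed oxa-Michael addition of a secondary alcohol to a terminal ynone is an established route to (E)-β-alkoxy vinyl ketones and forms the C1–O2 bond without touching the carbinol centre of 5.

**Step 4**
Reactants: 6 (1E,4S)-4-[(tert-butyldimethylsilyl)oxy]-1-[(2R)-pent-4-yn-2-yloxy]pent-1-en-3-one
Product: 8 (1Z,4S)-4-[(tert-butyldimethylsilyl)oxy]-2-iodo-1-[(2R)-pent-4-yn-2-yloxy]pent-1-en-3-one, via acetoxy iodo adduct 7 (not isolated)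
Conditions: NIS, AcOH, CH2Cl2, rt; then Et3N, 0 °C
Reagents that add atoms: N-iodosuccinimide, O=C1CCC(=O)N1I; acetic acid, CC(=O)O (its acetate is held only in 7)
Why: Electrophilic iodination of the push-pull enol ether at its α-carbon gives adduct 7, and base-induced loss of acetic acid (halogenation–elimination, as known for β-alkoxy acrylates) should restore the vinylogous ester as the Z iodide with iodine cis to the alkoxy group, the geometry ring A requires.

**Step 5**
Reactants: 8 (1Z,4S)-4-[(tert-butyldimethylsilyl)oxy]-2-iodo-1-[(2R)-pent-4-yn-2-yloxy]pent-1-en-3-one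
Product: 9 (2Z)-2-[(2R)-5-[(2S)-2-[(tert-butyldimethylsilyl)oxy]propanoyl]-2-methyl-2,3-dihydro-4H-pyran-4-ylidene]acetaldehyde
Conditions: Pd(OAc)2 (5 mol %), dppp (5 mol %), CO (1 atm), Et3SiH (slow addition), Et3N, DMF, 60 °C
Reagents that add atoms: carbon monoxide, [C-]#[O+]
Why: Oxidative addition of zerovalent palladium to the vinyl iodide, 6-exo-dig syn-carbopalladation of the terminal alkyne (closing ring A through C8a–C4a), CO insertion and hydride capture of the acylpalladium by the silane follow the known cyclization–carbonylation–hydride-capture cascade and the Pd-catalysed reductive carbonylation of vinyl halides, and the syn addition places palladium, and hence the formyl group, cis to C8a, which fixes the Z enal.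

**Step 6**
Reactants: 9 (2Z)-2-[(2R)-5-[(2S)-2-[(tert-butyldimethylsilyl)oxy]propanoyl]-2-methyl-2,3-dihydro-4H-pyran-4-ylidene]acetaldehyde
Product: 10 (2Z)-2-[(2R)-5-[(2S)-2-hydroxypropanoyl]-2-methyl-2,3-dihydro-4H-pyran-4-ylidene]acetaldehyde
Conditions: HF·pyridine, pyridine, THF, 0 °C
Reagents that add atoms: none
Why: Buffered fluoride-mediated desilylation should cleave the secondary silyl ether without a base that could enolize the dienal or open the vinylogous ester.

**Step 7**
Reactants: 10 (2Z)-2-[(2R)-5-[(2S)-2-hydroxypropanoyl]-2-methyl-2,3-dihydro-4H-pyran-4-ylidene]acetaldehyde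
Product: 11 (2Z)-2-[(2R)-2-methyl-5-(2-oxopropanoyl)-2,3-dihydro-4H-pyran-4-ylidene]acetaldehyde
Conditions: Dess–Martin periodinane, CH2Cl2, 0 °C → rt; non-aqueous work-up, used crude
Reagents that add atoms: none
Why: Dess–Martin oxidation converts the α-hydroxy ketone into the 1,2-dione under neutral conditions that the enal and the enol ether should tolerate, and it erases the sacrificial lactate stereocentre.

**Step 8**
Reactants: 11 (2Z)-2-[(2R)-2-methyl-5-(2-oxopropanoyl)-2,3-dihydro-4H-pyran-4-ylidene]acetaldehyde
Product: 12 (3R,7R)-7-hydroxy-3,7-dimethyl-3,4-dihydro-6H-isochromene-6,8(7H)-dione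
Conditions: (5aS,10bR)-2-mesityl-5a,10b-dihydro-4H,6H-indeno[2,1-b][1,2,4]triazolo[4,3-d][1,4]oxazin-2-ium chloride (15 mol %), iPr2NEt (15 mol %), 4 Å MS, toluene, rt
Reagents that add atoms: none
Why: The carbene freed from the triazolium salt adds to the aldehyde carbon C6 of 11, proton transfer gives a catalyst-bound enaminol (acyl anion equivalent), and this adds to the C7 carbonyl of the 1,2-dione before the carbene is expelled, leaving C6 as ketone and C7 as tertiary carbinol. The closest known reaction type is the intramolecular crossed aldehyde–ketone benzoin cyclization with chiral aminoindanol-derived triazolium carbenes, which gives six-membered α-ketols bearing a tertiary carbinol. Ring B (C4a, C5, C6, C7, C8, C8a) closes in the 6-exo-trig mode on the C7 carbonyl. The new quaternary centre C7 is set by the catalyst: the indane face of the carbene blocks one face of the enaminol and the enaminol O–H to ketone hydrogen bond orders the transition state, while the remote C3 centre has little say. The step needs acyl-anion instead of homoenolate reactivity (the β-carbon C4a is fully substituted and could only close three- or four-membered rings, and no protic nucleophile is present), attack at C7 instead of C8 (C8 is a deactivated vinylogous ester carbonyl and would give a five-membered ring) and the Z enal geometry built in step 5. Because C8a is already a fully substituted ring carbon, the product cannot tautomerize to a pseudo-symmetric vinylogous acid, so the C7 configuration should be kept.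

**Step 9**
Reactants: 12 (3R,7R)-7-hydroxy-3,7-dimethyl-3,4-dihydro-6H-isochromene-6,8(7H)-dione; 13 octadecanoyl chloride
Product: 14 (3R,7R)-3,7-dimethyl-6,8-dioxo-3,4,7,8-tetrahydro-6H-isochromen-7-yl octadecanoate
Conditions: Et3N, DMAP (cat.), CH2Cl2, 0 °C → rt
Reagents that add atoms: none
Why: DMAP-catalysed acyl transfer from the acid chloride (Steglich-type acylation) is the usual way to esterify the tertiary C7 hydroxyl of this ring system and breaks no bond at C7, so the configuration is retained.

**Compound list**

1 | ethyl (S)-2-[(tert-butyldimethylsilyl)oxy]propanoate | CCOC(=O)[C@H](C)O[Si](C)(C)C(C)(C)C | starting material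
2 | (S)-2-[(tert-butyldimethylsilyl)oxy]-N-methoxy-N-methylpropanamide | CON(C)C(=O)[C@H](C)O[Si](C)(C)C(C)(C)C | intermediate
3 | bromomagnesium (4S)-4-[(tert-butyldimethylsilyl)oxy]-3-[methoxy(methyl)amino]pent-1-yn-3-olate (chelate, mixture at C3) | C#CC(O[Mg]Br)(N(C)OC)[C@H](C)O[Si](C)(C)C(C)(C)C | intermediate
4 | (S)-4-[(tert-butyldimethylsilyl)oxy]pent-1-yn-3-one | C#CC(=O)[C@H](C)O[Si](C)(C)C(C)(C)C | intermediate
5 | (R)-pent-4-yn-2-ol | C[C@@H](O)CC#C | starting material
6 | (1E,4S)-4-[(tert-butyldimethylsilyl)oxy]-1-[(2R)-pent-4-yn-2-yloxy]pent-1-en-3-one | C#CC[C@@H](C)O/C=C/C(=O)[C@H](C)O[Si](C)(C)C(C)(C)C | intermediate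
7 | (4S)-4-[(tert-butyldimethylsilyl)oxy]-2-iodo-3-oxo-1-[(2R)-pent-4-yn-2-yloxy]pentyl acetate (mixture at C1 and C2) | C#CC[C@@H](C)OC(OC(C)=O)C(I)C(=O)[C@H](C)O[Si](C)(C)C(C)(C)C | intermediate
8 | (1Z,4S)-4-[(tert-butyldimethylsilyl)oxy]-2-iodo-1-[(2R)-pent-4-yn-2-yloxy]pent-1-en-3-one | C#CC[C@@H](C)O/C=C(I)/C(=O)[C@H](C)O[Si](C)(C)C(C)(C)C | intermediate
9 | (2Z)-2-[(2R)-5-[(2S)-2-[(tert-butyldimethylsilyl)oxy]propanoyl]-2-methyl-2,3-dihydro-4H-pyran-4-ylidene]acetaldehyde | C[C@@H]1C/C(=C/C=O)C(C(=O)[C@H](C)O[Si](C)(C)C(C)(C)C)=CO1 | intermediate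
10 | (2Z)-2-[(2R)-5-[(2S)-2-hydroxypropanoyl]-2-methyl-2,3-dihydro-4H-pyran-4-ylidene]acetaldehyde | C[C@@H]1C/C(=C/C=O)C(C(=O)[C@H](C)O)=CO1 | intermediate
11 | (2Z)-2-[(2R)-2-methyl-5-(2-oxopropanoyl)-2,3-dihydro-4H-pyran-4-ylidene]acetaldehyde | C[C@@H]1C/C(=C/C=O)C(C(=O)C(C)=O)=CO1 | intermediate
12 | (3R,7R)-7-hydroxy-3,7-dimethyl-3,4-dihydro-6H-isochromene-6,8(7H)-dione | O[C@]1(C)C(=O)C=C2C[C@@H](C)OC=C2C1=O | intermediate
13 | octadecanoyl chloride (stearoyl chloride) | CCCCCCCCCCCCCCCCCC(=O)Cl | starting material
14 | (3R,7R)-3,7-dimethyl-6,8-dioxo-3,4,7,8-tetrahydro-6H-isochromen-7-yl octadecanoate | CCCCCCCCCCCCCCCCCC(=O)O[C@]1(C)C(=O)C=C2C[C@@H](C)OC=C2C1=O | target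

**Step count and risks**

Total steps: 9. Longest linear sequence: 9 steps (1 to 14); 7 steps from 5.

Steps most likely to fail:

1. Step 8. The carbene may add only slowly to the donor-substituted (push-pull) aldehyde, closure may go onto C8 to give a five-membered ring, or the facial discrimination at C7 may be poor. Fallback: from 9, LiN(SiMe3)2 in THF at −78 °C should deprotonate C7–H of the silyloxy ketone, and the enolate adds to the C6 aldehyde in an intramolecular aldol reaction that closes the same C6–C7 bond. This gives the silyl-protected aldol F1 together with its C7 epimer. Dess–Martin periodinane then oxidizes the C6 carbinol to the silyl-protected dione F2. HF·pyridine removes the tertiary silyl group, and the route is rejoined at 12 after chromatographic separation of the C7 epimers, which are diastereomers because C3 is fixed.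

2. Step 5. Hydride capture may occur before cyclization or before CO insertion (simple reduction), the terminal alkyne may couple intermolecularly with the vinyl iodide, or the enal may be over-reduced. Fallback: from 8, the same cyclization is ended by methanol instead of hydride (PdCl2(PPh3)2, CO 1 atm, MeOH, Et3N, DMF, 60 °C; cyclic carbopalladation–carbonylative esterification) to give the Z methyl ester F3. iBu2AlH (CH2Cl2, −78 °C) reduces ester and ketone to the allylic diol F4. MnO2 (CH2Cl2, rt) oxidizes both allylic alcohols, and the route is rejoined at 9.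

3. Step 7. The hydroxy aldehyde may close to a lactol that is over-oxidized to a lactone, or the dione may hydrate or decompose during isolation. Fallback: from 8, HF·pyridine gives the iodo hydroxy ketone F5 and Dess–Martin periodinane gives the iodo 1,2-dione F6. The palladium cyclization–formylation of step 5 (Pd(OAc)2, dppp, CO, Et3SiH, Et3N, DMF) applied to F6 then gives 11 directly, so that no hydroxy aldehyde is ever present.

**Further compounds**

F1 | step 8 | (3R,7R)-7-[(tert-butyldimethylsilyl)oxy]-6-hydroxy-3,7-dimethyl-3,4,6,7-tetrahydro-8H-isochromen-8-one (mixture at C6) | CC(C)(C)[Si](C)(C)O[C@]1(C)C(O)C=C2C[C@@H](C)OC=C2C1=O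
F2 | step 8 | (3R,7R)-7-[(tert-butyldimethylsilyl)oxy]-3,7-dimethyl-3,4-dihydro-6H-isochromene-6,8(7H)-dione | CC(C)(C)[Si](C)(C)O[C@]1(C)C(=O)C=C2C[C@@H](C)OC=C2C1=O
F3 | step 5 | methyl (2Z)-2-[(2R)-5-[(2S)-2-[(tert-butyldimethylsilyl)oxy]propanoyl]-2-methyl-2,3-dihydro-4H-pyran-4-ylidene]acetate | C[C@@H]1C/C(=C/C(=O)OC)C(C(=O)[C@H](C)O[Si](C)(C)C(C)(C)C)=CO1
F4 | step 5 | (2S)-2-[(tert-butyldimethylsilyl)oxy]-1-[(2R,4Z)-4-(2-hydroxyethylidene)-2-methyl-3,4-dihydro-2H-pyran-5-yl]propan-1-ol (mixture at C1) | C[C@@H]1C/C(=C/CO)C(C(O)[C@H](C)O[Si](C)(C)C(C)(C)C)=CO1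
F5 | step 7 | (1Z,4S)-4-hydroxy-2-iodo-1-[(2R)-pent-4-yn-2-yloxy]pent-1-en-3-one | C#CC[C@@H](C)O/C=C(I)/C(=O)[C@H](C)O
F6 | step 7 | (1Z)-2-iodo-1-[(2R)-pent-4-yn-2-yloxy]pent-1-ene-3,4-dione | C#CC[C@@H](C)O/C=C(I)/C(=O)C(C)=O
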